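## Retrosynthetic overview

1. Rings: A cyclohexane, B spiro δ-lactone, C spiro tetrahydrofuran, D tetrahydropyran, E 1,3-dioxolane, F γ-lactone. The target comes from oxidative lactonisation (ring B, last) after Baeyer–Villiger insertion of the ring-F oxygen into cyclobutanone 24.
2. 24 comes from an intramolecular ketene–enol ether [2+2] of 23. The ketene C=O carbon bonds to the enol-ether β-CH (the later lactone C(=O)–CH bond) and the ketene α-carbon bonds to the O–CH carbon (the later O–CH/C(CH3) bond); ring E and the four-membered ring close together.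
3. Enabling feature: the orthoester carbon joins the ring-D oxygen (on the O–CH carbon) and the ring-E oxygen (on the methyl-bearing ketal carbon) in one O–C–O unit. Ring E is therefore a three-atom tether from a ketene to a dihydropyran C=C, and the acyl–O–C(CH3)(O) unit of ring F is the Baeyer–Villiger retron of an α-alkoxy-α-methylcyclobutanone.
4. Orthoester enol ether 20 comes from lactate-for-methoxy exchange on 17, which comes from a hetero-Diels–Alder reaction of (E)-crotonaldehyde with ketene acetal 15 (ring D; quaternary carbon, CH(CH3) and orthoester carbon set), made from spiro lactone 13.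
5. 13 comes from (R)-carvone (ring A) by two α′-alkylations, allylzinc addition and lactonisation (ring C), hydroxyl-directed epoxidation and reductive opening. Ring order: A, C, D, E (with the cyclobutanone), F, B.

Key step: step 12

Remark: the lactate centre (S, from 18) and the α-methyl centre of lactones 10–14 need no control; both are planarised (in 23 and in 15) before the corresponding stereocentres of the target are set.
Remark: benzyl 3-iodopropyl ether 4 is taken as a catalogue compound.

## Route

Step 1
Reactants: 1 (R)-(−)-carvone; 2 benzyl chloromethyl ether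
Product: 3 6-(benzyloxymethyl)carvone (CH2OBn trans to isopropenyl)
Conditions: LiN(iPr)2 (1.05 equiv), THF, −78 °C; then 2, −78 → −30 °C
Reagents that add atoms: benzyl chloromethyl ether, ClCOCc1ccccc1
Why: Kinetic deprotonation of the enone at the α′-CH2 and SN2 alkylation of the lithium enolate (enolate alkylation) should give the trans product, whose new centre is planarised again in step 2.

Step 2
Reactants: 3; 4 benzyl 3-iodopropyl ether
Product: 5 6-(benzyloxymethyl)-6-(3-benzyloxypropyl)carvone (CH2OBn cis to isopropenyl)
Conditions: LiN(iPr)2 (1.2 equiv), THF–DMPU, −78 °C; then 4, −78 → −10 °C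
Reagents that add atoms: benzyl 3-iodopropyl ether, ICCCOCc1ccccc1
Why: Second enolate alkylation at the same carbon, in which the iodide should approach the tetrasubstituted enolate anti to the neighbouring isopropenyl group, so that the benzyloxymethyl group ends cis to isopropenyl and the quaternary centre of ring A is set.

Step 3
Reactants: 5; 6 ethyl 2-(bromomethyl)acrylate
Product: 8 tertiary allylic alcohol carrying the 2-(ethoxycarbonyl)allyl group (OH cis to CH2OBn), via allylzinc bromide 7 (not isolated)
Conditions: Zn dust, THF, 6, 0 → 20 °C; then 5, 0 °C → rt; sat. aq NH4Cl, 0 °C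
Reagents that add atoms: ethyl 2-(bromomethyl)acrylate, C=C(CBr)C(=O)OCC
Why: Reformatsky-type (Barbier) 1,2-addition of the allylzinc reagent to the enone carbonyl should occur anti to the pseudoaxial benzyloxymethyl group on the adjacent quaternary carbon, giving the alcohol cis to that group, and the cold quench keeps the open hydroxy ester.

Step 4
Reactants: 8
Product: 9 epoxy alcohol (epoxide cis to the tertiary OH)
Conditions: VO(acac)2 (5 mol %), t-BuOOH (1.5 equiv, decane), PhMe, 0 °C → rt
Reagents that add atoms: tert-butyl hydroperoxide, CC(C)(C)OO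
Why: Hydroxyl-directed vanadium-catalysed epoxidation of the tertiary allylic alcohol should oxidise the ring alkene syn to the OH, leaving the electron-poor acrylate and the remote isopropenyl group untouched.

Step 5
Reactants: 9
Product: 11 spiro α-methyl-γ-lactone epoxide (ring C closed as lactone), via saturated hydroxy ester 10 (not isolated)
Conditions: LiBH(s-Bu)3 (2.3 equiv), THF, −78 °C; MeOH, −78 °C → rt; H2O
Reagents that add atoms: none
Why: Conjugate hydride reduction of the β-unsubstituted acrylate by the bulky borohydride, then alkoxide-driven lactonisation of the tertiary alcohol on the saturated ester (5-exo-trig), should give the lactone as an epimer mixture at the α-methyl carbon, which is planarised in step 8.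

Step 6
Reactants: 11
Product: 12 hydroxy lactone (secondary OH and adjacent ring methyl cis)
Conditions: Cp2TiCl2 (20 mol %), Zn dust, 2,4,6-collidine·HCl, 1,4-cyclohexadiene, THF, rt
Reagents that add atoms: none
Why: Titanocene-mediated radical epoxide opening (trivalent titanium, Cp2TiCl, cleaves the C–O bond at the tertiary carbon) should give the tertiary radical, which takes a hydrogen atom from 1,4-cyclohexadiene anti to the bulky titanium alkoxide, so the methyl group ends cis to the new secondary OH.

Step 7
Reactants: 12
Product: 13 tribenzyl ether spiro lactone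
Conditions: 2-benzyloxy-1-methylpyridinium triflate (2 equiv), MgO, PhCF3, 85 °C
Reagents that add atoms: 2-benzyloxy-1-methylpyridinium trifluoromethanesulfonate, C[n+]1ccccc1OCc1ccccc1.[O-]S(=O)(=O)C(F)(F)F
Why: Neutral thermal benzyl transfer from the 2-benzyloxypyridinium salt (SN1-type O-benzylation) should protect the secondary alcohol without enolising the lactone; no stereocentre is touched.

Step 8
Reactants: 13
Product: 15 spiro 2-methoxy-3-methyl-4,5-dihydrofuran (cyclic ketene acetal), via O-methyl lactonium tetrafluoroborate 14 (not isolated)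
Conditions: Me3OBF4 (1.3 equiv), CH2Cl2, 0 °C → rt; i-Pr2NEt, −78 → 0 °C; pentane, filtration through basic alumina under Ar
Reagents that add atoms: trimethyloxonium tetrafluoroborate, C[O+](C)C.F[B-](F)(F)F
Why: O-Methylation of the lactone carbonyl by the oxonium salt should give the dialkoxycarbenium ion, whose acidic α-CH is removed by the hindered amine to give the tetrasubstituted ketene acetal (O-alkylation then deprotonation), erasing the α-stereocentre.

Step 9
Reactants: 15; 16 (E)-crotonaldehyde
Product: 17 cis-fused bicyclic methyl orthoester enol ether (ring D; methoxy and both ring methyls on one face)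
Conditions: 16 (5 equiv), PhMe, K2CO3 (trace), sealed tube, 80 °C
Reagents that add atoms: (E)-crotonaldehyde, C/C=C/C=O
Why: Thermal inverse-electron-demand hetero-Diels–Alder reaction of the s-cis enal with the ketene acetal should occur on the dihydrofuran face anti to the quaternary ring-A carbon (the other flank carries only an equatorial H), through the transition state with the spiro ring exo and the methyl/methoxy pair endo, which places the two methyl groups cis while cis ring fusion fixes the orthoester carbon.

Step 10
Reactants: 17; 18 methyl (S)-lactate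
Product: 20 lactate orthoester methyl ester, via silylated lactate 19 (not isolated)
Conditions: 18 (4 equiv), N,O-bis(trimethylsilyl)acetamide, CH2Cl2, rt; then 17, Me3SiOTf (5 mol %), 2,6-di-tert-butyl-4-methylpyridine (10 mol %), −40 → 0 °C, reduced pressure; Et3N
Reagents that add atoms: methyl (S)-lactate, C[C@H](O)C(=O)OC
Why: Silyl triflate-catalysed transorthoesterification under aprotic conditions should ionise the exocyclic methoxy group to the bicyclic dioxocarbenium ion, which the silyl ether can recapture only on the convex face, so the orthoester configuration is retained while volatile MeOSiMe3 is removed to drive the exchange.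

Step 11
Reactants: 20
Product: 21 potassium carboxylate of the lactate orthoester
Conditions: KOSiMe3 (1.1 equiv), THF, rt
Reagents that add atoms: potassium trimethylsilanolate, C[Si](C)(C)[O-].[K+]
Why: Anhydrous ester cleavage by the silanolate should give the potassium carboxylate directly, leaving the base-stable orthoester and enol ether intact.

Step 12
Reactants: 21
Product: 24 cage cyclobutanone (rings A, C, D, E plus fused cyclobutanone), via mixed sulfonic anhydride 22 (not isolated), via ketene 23 (not isolated)
Conditions: TsCl (1.3 equiv), Et3N (6 equiv), PhMe (0.005 M), 0 → 100 °C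
Reagents that add atoms: none
Why: Tosylation of the carboxylate gives the mixed anhydride, from which Et3N eliminates sulfonate to form the alkoxy(methyl)ketene; its electrophilic central carbon bonds to the nucleophilic β-carbon of the cyclic enol ether while the ketene α-carbon bonds to the oxygen-bearing alkene carbon in an asynchronous thermal [2+2] cycloaddition, the closest known type being the intramolecular alkoxyketene–alkene cycloaddition of 2-(alkenyloxy)propanoyl derivatives. Ring E closes in the fused five-membered mode through the three-atom O–C(orthoester)–O tether, and the cyclobutanone closes across the former C=C, giving a 6,8-dioxabicyclo[3.2.1]octane core with the four-membered ring fused on it. The three new stereocentres (ring CH next to C=O, O–CH, methyl-bearing quaternary carbon) are set by the tether: the ketene hangs from the orthoester oxygen that is cis to both ring methyl groups and can reach only that face of the alkene, and cis fusion of the four- and five-membered rings fixes the quaternary centre. Regioselectivity is secured twice, by the polarity of the enol ether and by the tether length. Chemoselectivity over the isopropenyl group and over ketene dimerisation should follow from intramolecularity and high dilution.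

Step 13
Reactants: 24
Product: 25 cyclobutanone tertiary alcohol
Conditions: Co(acac)2 (20 mol %), PhSiH3, O2 (1 atm), THF–i-PrOH, rt
Reagents that add atoms: dioxygen, O=O
Why: Mukaiyama hydration (cobalt hydride hydrogen-atom transfer to the 1,1-disubstituted alkene, O2 capture of the tertiary radical, reduction) should give the Markovnikov tertiary alcohol, and is placed before the peracid step so that no alkene competes there.

Step 14
Reactants: 25
Product: 26 tribenzyl ether cage γ-lactone (ring F closed)
Conditions: mCPBA (1.2 equiv), NaHCO3, CH2Cl2, 0 °C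
Reagents that add atoms: 3-chloroperoxybenzoic acid, OOC(=O)c1cccc(Cl)c1
Why: Baeyer–Villiger oxidation of the strained cyclobutanone, in which the fully substituted oxygen-bearing α-carbon should migrate with retention, inserts the ring oxygen between the carbonyl and the methyl-bearing carbon to give the γ-lactone acyl ketal.

Step 15
Reactants: 26
Product: 27 tetraol (two primary, one secondary, one tertiary OH)
Conditions: H2 (1 atm), 10% Pd/C, EtOAc, rt
Reagents that add atoms: none
Why: Hydrogenolysis of the three benzyl ethers over palladium under neutral conditions should leave lactone, orthoester and acyl ketal untouched.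

Step 16
Reactants: 27
Product: 29 chermebilaene B, via lactol 28 (not isolated)
Conditions: TEMPO (20 mol %), PhI(OAc)2 (2.5 equiv), NaHCO3, CH2Cl2, rt
Reagents that add atoms: none
Why: Oxoammonium (TEMPO) oxidation should select the unhindered primary alcohol over the neopentyl primary and the hindered secondary one, the aldehyde being trapped by the neopentyl OH as the six-membered lactol and oxidised again to the δ-lactone of ring B (oxidative lactonisation of a 1,5-diol).

## Compound list

1 | (R)-(−)-carvone | CC1=CC[C@@H](C(C)=C)CC1=O | starting material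
2 | benzyl chloromethyl ether | ClCOCc1ccccc1 | starting material
3 | 6-(benzyloxymethyl)carvone, CH2OBn trans to isopropenyl | CC1=CC[C@@H](C(C)=C)[C@H](COCc2ccccc2)C1=O | intermediate
4 | benzyl 3-iodopropyl ether | ICCCOCc1ccccc1 | starting material
5 | 6-(benzyloxymethyl)-6-(3-benzyloxypropyl)carvone, CH2OBn cis and propyl chain trans to isopropenyl | CC1=CC[C@@H](C(C)=C)[C@](COCc2ccccc2)(CCCOCc2ccccc2)C1=O | intermediate
6 | ethyl 2-(bromomethyl)acrylate | C=C(CBr)C(=O)OCC | starting material
7 | [2-(ethoxycarbonyl)allyl]zinc bromide | C=C(C[Zn]Br)C(=O)OCC | intermediate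
8 | ethyl 2-(cyclohexenylmethyl)acrylate tertiary alcohol from 5; OH cis to CH2OBn and isopropenyl, new CH2 trans | CC1=CC[C@@H](C(C)=C)[C@](COCc2ccccc2)(CCCOCc2ccccc2)[C@]1(O)CC(=C)C(=O)OCC | intermediate
9 | epoxy alcohol of 8; ring epoxide cis to the tertiary OH | C[C@]12O[C@H]1C[C@@H](C(C)=C)[C@](COCc3ccccc3)(CCCOCc3ccccc3)[C@]2(O)CC(=C)C(=O)OCC | intermediate
10 | saturated epoxy hydroxy ester (ethyl 2-methylpropanoate side chain, both epimers at the α-methyl carbon) | C[C@]12O[C@H]1C[C@@H](C(C)=C)[C@](COCc3ccccc3)(CCCOCc3ccccc3)[C@]2(O)CC(C)C(=O)OCC | intermediate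
11 | spiro α-methyl-γ-butyrolactone epoxide; lactone O cis to epoxide O; both epimers at the α-methyl carbon | C[C@]12O[C@H]1C[C@@H](C(C)=C)[C@](COCc4ccccc4)(CCCOCc4ccccc4)[C@]23CC(C)C(=O)O3 | intermediate
12 | spiro hydroxy lactone; secondary OH, adjacent ring methyl and lactone O all cis; both epimers at the α-methyl carbon | C[C@H]1[C@@H](O)C[C@@H](C(C)=C)[C@](COCc3ccccc3)(CCCOCc3ccccc3)[C@]12CC(C)C(=O)O2 | intermediate
13 | tribenzyl ether spiro lactone (O-benzyl derivative of 12) | C[C@H]1[C@@H](OCc3ccccc3)C[C@@H](C(C)=C)[C@](COCc3ccccc3)(CCCOCc3ccccc3)[C@]12CC(C)C(=O)O2 | intermediate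
14 | O-methyl lactonium tetrafluoroborate of 13 | C[C@H]1[C@@H](OCc3ccccc3)C[C@@H](C(C)=C)[C@](COCc3ccccc3)(CCCOCc3ccccc3)[C@]12CC(C)C(OC)=[O+]2.F[B-](F)(F)F | intermediate
15 | spiro 2-methoxy-3-methyl-4,5-dihydrofuran (cyclic ketene acetal) | C[C@H]1[C@@H](OCc3ccccc3)C[C@@H](C(C)=C)[C@](COCc3ccccc3)(CCCOCc3ccccc3)[C@]12CC(C)=C(OC)O2 | intermediate
16 | (E)-crotonaldehyde | C/C=C/C=O | starting material
17 | cis-fused furo[2,3-b]pyran methyl orthoester enol ether; methoxy, angular methyl and ring methyl on one face | C[C@H]1[C@@H](OCc3ccccc3)C[C@@H](C(C)=C)[C@](COCc3ccccc3)(CCCOCc3ccccc3)[C@]12C[C@]1(C)[C@@H](C)C=CO[C@]1(OC)O2 | intermediate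
18 | methyl (S)-lactate | C[C@H](O)C(=O)OC | starting material
19 | methyl (S)-2-(trimethylsilyloxy)propanoate | C[C@H](O[Si](C)(C)C)C(=O)OC | intermediate
20 | lactate orthoester methyl ester (methoxy of 17 replaced by the lactate oxygen, same configuration) | C[C@H]1[C@@H](OCc3ccccc3)C[C@@H](C(C)=C)[C@](COCc3ccccc3)(CCCOCc3ccccc3)[C@]12C[C@]1(C)[C@@H](C)C=CO[C@]1(O[C@@H](C)C(=O)OC)O2 | intermediate
21 | potassium carboxylate of 20 | C[C@H]1[C@@H](OCc3ccccc3)C[C@@H](C(C)=C)[C@](COCc3ccccc3)(CCCOCc3ccccc3)[C@]12C[C@]1(C)[C@@H](C)C=CO[C@]1(O[C@@H](C)C(=O)[O-])O2.[K+] | intermediate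
22 | mixed carboxylic p-toluenesulfonic anhydride | C[C@H]1[C@@H](OCc3ccccc3)C[C@@H](C(C)=C)[C@](COCc3ccccc3)(CCCOCc3ccccc3)[C@]12C[C@]1(C)[C@@H](C)C=CO[C@]1(O[C@@H](C)C(=O)OS(=O)(=O)c3ccc(C)cc3)O2 | intermediate
23 | orthoester-tethered alkoxy(methyl)ketene | C[C@H]1[C@@H](OCc3ccccc3)C[C@@H](C(C)=C)[C@](COCc3ccccc3)(CCCOCc3ccccc3)[C@]12C[C@]1(C)[C@@H](C)C=CO[C@]1(OC(C)=C=O)O2 | intermediate
24 | cage cyclobutanone (orthoester, dioxolane and fused α-alkoxy-α-methylcyclobutanone; isopropenyl, three OBn) | C[C@H]1[C@@H](OCc5ccccc5)C[C@@H](C(C)=C)[C@](COCc5ccccc5)(CCCOCc5ccccc5)[C@]12C[C@]1(C)[C@@H](C)[C@H]3C(=O)[C@@]4(C)O[C@@]1(O[C@@H]34)O2 | intermediate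
25 | cage cyclobutanone with 2-hydroxypropan-2-yl group | C[C@H]1[C@@H](OCc5ccccc5)C[C@@H](C(C)(C)O)[C@](COCc5ccccc5)(CCCOCc5ccccc5)[C@]12C[C@]1(C)[C@@H](C)[C@H]3C(=O)[C@@]4(C)O[C@@]1(O[C@@H]34)O2 | intermediate
26 | tribenzyl ether cage γ-lactone | C[C@H]1[C@@H](OCc5ccccc5)C[C@@H](C(C)(C)O)[C@](COCc5ccccc5)(CCCOCc5ccccc5)[C@]12C[C@]1(C)[C@@H](C)[C@H]3C(=O)O[C@@]4(C)O[C@@]1(O[C@@H]34)O2 | intermediate
27 | tetraol (hydroxymethyl and 3-hydroxypropyl on the quaternary ring-A carbon) | C[C@H]1[C@@H](O)C[C@@H](C(C)(C)O)[C@](CO)(CCCO)[C@]12C[C@]1(C)[C@@H](C)[C@H]3C(=O)O[C@@]4(C)O[C@@]1(O[C@@H]34)O2 | intermediate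
28 | spiro δ-lactol (both epimers at the lactol carbon) | C[C@H]1[C@@H](O)C[C@@H](C(C)(C)O)[C@]2(CCC(O)OC2)[C@]12C[C@]1(C)[C@@H](C)[C@H]3C(=O)O[C@@]4(C)O[C@@]1(O[C@@H]34)O2 | intermediate
29 | chermebilaene B | C[C@H]1[C@@H](O)C[C@@H](C(C)(C)O)[C@]2(CCC(=O)OC2)[C@]12C[C@]1(C)[C@@H](C)[C@H]3C(=O)O[C@@]4(C)O[C@@]1(O[C@@H]34)O2 | target

## Step count and risks

Total step count: 16. Longest linear sequence: 16 steps, from (R)-carvone 1.

**Step 12 (key step).** The ketene may oligomerise, or the orthoester enol ether may be opened by triethylammonium salts at 100 °C, before the cycloaddition occurs. The fallback replaces the ketene by a more electrophilic keteniminium ion; it sets out from 17 and comes back at 24.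
- N,N-Dimethyl-(S)-lactamide is silylated in the flask with N,O-bis(trimethylsilyl)acetamide to the silyl ether F1.
- F1 is exchanged onto 17 under the Me3SiOTf protocol of step 10, giving the dimethylamide orthoester F2.
- Tf2O and 2,6-di-tert-butyl-4-methylpyridine in 1,2-dichloroethane at 0 °C convert the amide into the keteniminium triflate F3.
- F3 should undergo the same tether-controlled [2+2] at or below room temperature to the cyclobutaniminium triflate F4.
- Hydrolysis with aqueous NaHCO3 gives 24.

**Step 10.** The exchange may stall because the equilibrium does not favour the less electron-rich lactate oxygen, or the pyran may open by loss of the enol oxygen. The fallback installs the lactate before ring D exists; it sets out from 15 and comes back at 20.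
- Methyl (S)-lactate 18 is added across the ketene acetal (neat, trace pivalic acid, rt), giving the mixed methyl lactyl orthoester F5.
- Heating in xylene with catalytic 2,4,6-trimethylbenzoic acid while methanol distils (Johnson–Claisen-type orthoester to ketene acetal conversion) gives the lactate ketene acetal F6.
- F6 undergoes the hetero-Diels–Alder reaction with (E)-crotonaldehyde 16 as in step 9 and gives 20 directly.

**Step 9.** The cycloaddition between a tetrasubstituted ketene acetal and a β-substituted enal may be slow enough for aldehyde polymerisation or ketene acetal hydrolysis to win, or endo/exo control may be poor. The fallback forms the C–C bond stepwise under catalyst control; it sets out from 13 and comes back at 17.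
- LiN(iPr)2 and Me3SiCl give the silyl ketene acetal F7.
- Mukaiyama–Michael addition to (E)-crotonaldehyde under iminium catalysis with a 5-benzyl-2-tert-butyl-3-methylimidazolidin-4-one trifluoroacetate salt (enantiomer chosen for the methyl-bearing methine) gives the lactone aldehyde F8; the quaternary carbon is set by attack anti to the quaternary ring-A carbon.
- Me3OBF4 with 2,6-di-tert-butyl-4-methylpyridine methylates the lactone carbonyl to the lactonium salt F9.
- F9 is captured by the aldehyde oxygen in a six-membered ring and loses the α-proton to give 17. This last cascade is the least precedented operation in the fallback.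

Further compounds
F1 | step 12 | (S)-N,N-dimethyl-2-(trimethylsilyloxy)propanamide | C[C@H](O[Si](C)(C)C)C(=O)N(C)C
F2 | step 12 | dimethylamide orthoester (amide analogue of 20) | C[C@H]1[C@@H](OCc3ccccc3)C[C@@H](C(C)=C)[C@](COCc3ccccc3)(CCCOCc3ccccc3)[C@]12C[C@]1(C)[C@@H](C)C=CO[C@]1(O[C@@H](C)C(=O)N(C)C)O2
F3 | step 12 | orthoester-tethered keteniminium triflate | C[C@H]1[C@@H](OCc3ccccc3)C[C@@H](C(C)=C)[C@](COCc3ccccc3)(CCCOCc3ccccc3)[C@]12C[C@]1(C)[C@@H](C)C=CO[C@]1(OC(C)=C=[N+](C)C)O2.[O-]S(=O)(=O)C(F)(F)F
F4 | step 12 | cage cyclobutaniminium triflate | C[C@H]1[C@@H](OCc5ccccc5)C[C@@H](C(C)=C)[C@](COCc5ccccc5)(CCCOCc5ccccc5)[C@]12C[C@]1(C)[C@@H](C)[C@H]3C(=[N+](C)C)[C@@]4(C)O[C@@]1(O[C@@H]34)O2.[O-]S(=O)(=O)C(F)(F)F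
F5 | step 10 | mixed methyl lactyl orthoester of lactone 13 | C[C@H]1[C@@H](OCc3ccccc3)C[C@@H](C(C)=C)[C@](COCc3ccccc3)(CCCOCc3ccccc3)[C@]12CC(C)C(OC)(O[C@@H](C)C(=O)OC)O2
F6 | step 10 | lactate ketene acetal | C[C@H]1[C@@H](OCc3ccccc3)C[C@@H](C(C)=C)[C@](COCc3ccccc3)(CCCOCc3ccccc3)[C@]12CC(C)=C(O[C@@H](C)C(=O)OC)O2
F7 | step 9 | trimethylsilyl ketene acetal of lactone 13 | C[C@H]1[C@@H](OCc3ccccc3)C[C@@H](C(C)=C)[C@](COCc3ccccc3)(CCCOCc3ccccc3)[C@]12CC(C)=C(O[Si](C)(C)C)O2
F8 | step 9 | α-quaternary lactone aldehyde | C[C@H]1[C@@H](OCc3ccccc3)C[C@@H](C(C)=C)[C@](COCc3ccccc3)(CCCOCc3ccccc3)[C@]12C[C@](C)([C@@H](C)CC=O)C(=O)O2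
F9 | step 9 | O-methyl lactonium tetrafluoroborate of F8 | C[C@H]1[C@@H](OCc3ccccc3)C[C@@H](C(C)=C)[C@](COCc3ccccc3)(CCCOCc3ccccc3)[C@]12C[C@](C)([C@@H](C)CC=O)C(OC)=[O+]2.F[B-](F)(F)F
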